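**Retrosynthetic overview**

1. The guanine is made last: its imidazole ring (C8 and the C8–ring A bond) comes from ortho-formyl phenol 19 and triaminopyrimidinone 20 by an oxidative Traube closure, and the formyl group comes from ortho-formylation of macrocyclic phenol 17.
2. The piperazine and the 14-membered macrocycle are closed together, by head-to-tail double reductive amination of bis(α-amino aldehyde) 15 across the preformed ring A–O–ring B diaryl ether.
3. The strategy rests on piperazine C2 and C5: each carries nitrogen, a benzylic CH2 (to ring B and to ring A) and a ring CH2, so each maps onto a branched allylic amine ArCH2–CH(N)–CH=CH2, the vinyl group being cut down by ozonolysis to the carbon that ends as ring C3 or C6.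
4. Both C–N bonds and both stereocentres come from a twofold catalytic asymmetric Overman rearrangement of (E,E)-bis(trichloroacetimidate) 9 to (S,S)-bis(trichloroacetamide) 10 with the palladacycle (S)-COP-Cl, [Pd(μ-Cl)(oxazolinylcyclopentadienyl-C,N)Co(η4-C4Ph4)]2.
5. Compound 9 comes from an SNAr diaryl ether (1 + 2), bis(benzylic bromide) 5 and a twofold E-retentive Stille coupling. Ring order: rings A and B are bought, then macrocycle plus piperazine (step 9), then the guanine imidazole (step 12).

Key step: step 6

Assumption: stannane 6 is taken as a purchasable, geometrically pure E reagent (otherwise one step from propargyl alcohol and Bu3SnH), and 20 is used as its commercial sulfate salt. Ring A is the benzyloxy/phenol ring and ring B the para-phenylene ring. Steps 4 and 5 consume one molecule of the monofunctional partner per arm, so two molecules in all; the second molecule is entered on the line of reagents that add atoms.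

**Route**

Step 1
Reactants: 1 4-(benzyloxy)-3-hydroxybenzaldehyde; 2 4-fluorobenzaldehyde
Product: 3 4-(benzyloxy)-3-(4-formylphenoxy)benzaldehyde
Conditions: K2CO3, DMAc, 140 °C
Reagents that add atoms: none
Why: Nucleophilic aromatic substitution (SNAr): the phenoxide of 1 displaces the fluoride para to the formyl group of 2 through a Meisenheimer adduct, which fixes the ring A pattern (ether oxygen ortho to OBn, carbon arm para to OBn) without a regiochemical question.

Step 2
Reactants: 3 4-(benzyloxy)-3-(4-formylphenoxy)benzaldehyde
Product: 4 [4-(benzyloxy)-3-[4-(hydroxymethyl)phenoxy]phenyl]methanol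
Conditions: NaBH4, MeOH/THF, 0 °C to rt
Reagents that add atoms: none
Why: Borohydride reduction of both aryl aldehydes to benzylic alcohols; the ethers are inert.

Step 3
Reactants: 4 [4-(benzyloxy)-3-[4-(hydroxymethyl)phenoxy]phenyl]methanol
Product: 5 1-(benzyloxy)-4-(bromomethyl)-2-[4-(bromomethyl)phenoxy]benzene
Conditions: CBr4, PPh3, CH2Cl2, 0 °C; used without storage
Reagents that add atoms: carbon tetrabromide, BrC(Br)(Br)Br
Why: Appel reaction: bromide displaces the alkoxyphosphonium groups under neutral conditions, so the benzyl aryl ether never meets HBr.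

Step 4
Reactants: 5 1-(benzyloxy)-4-(bromomethyl)-2-[4-(bromomethyl)phenoxy]benzene; 6 (E)-3-(tributylstannyl)prop-2-en-1-ol
Product: 7 (2E)-4-[4-(benzyloxy)-3-{4-[(2E)-4-hydroxybut-2-en-1-yl]phenoxy}phenyl]but-2-en-1-ol
Conditions: 6 (2.2 equiv in all), Pd2(dba)3 (cat.), P(2-furyl)3, THF, 60 °C
Reagents that add atoms: (E)-3-(tributylstannyl)prop-2-en-1-ol as the second equivalent of 6, CCCC[Sn](CCCC)(CCCC)/C=C/CO
Why: Twofold Stille coupling, one molecule of 6 per benzylic bromide: zerovalent palladium inserts into each benzylic C–Br bond, the alkenyl group is transferred from tin with retention and reductive elimination forms both ArCH2–CH= bonds, so the E geometry of both alkenes is carried over from 6.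

Step 5
Reactants: 7 (E,E)-bis(allylic alcohol); 8 trichloroacetonitrile
Product: 9 (E,E)-bis(allylic 2,2,2-trichloroacetimidate) of 7
Conditions: Cl3CCN (2.5 equiv in all), DBU (cat.), CH2Cl2, 0 °C; rapid filtration through Et3N-deactivated silica
Reagents that add atoms: trichloroacetonitrile as the second equivalent of 8, N#CC(Cl)(Cl)Cl
Why: Base-catalysed addition of each of the two primary allylic alkoxides to one molecule of the electron-poor nitrile (trichloroacetimidate formation), which leaves the alkene geometry untouched.

Step 6
Reactants: 9 (E,E)-bis(allylic trichloroacetimidate)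
Product: 10 2,2,2-trichloro-N-[(2S)-1-{4-[2-(benzyloxy)-5-{(2S)-2-[(trichloroacetyl)amino]but-3-en-1-yl}phenoxy]phenyl}but-3-en-2-yl]acetamide
Conditions: (S)-COP-Cl, [Pd(μ-Cl){(η5-(S)-(pR)-2-(4-isopropyl-2-oxazolinyl)cyclopentadienyl-C,N)Co(η4-C4Ph4)}]2 (5 mol % per imidate), CH2Cl2, 38 °C, acid-free
Reagents that add atoms: none
Why: Each (E)-alkene is activated by coordination to the divalent palladium of the palladacycle, the imidate nitrogen adds to the alkene carbon that bears the ArCH2 group on the face away from the metal to give a six-membered cyclic σ-alkylpalladium intermediate, and ring opening with C–O cleavage and loss of the metal releases the allylic trichloroacetamide, overall a cyclisation-induced [3,3] rearrangement driven by formation of the amide C=O. The closest known reaction is the catalytic asymmetric Overman rearrangement of (E)-trichloroacetimidates of primary allylic alcohols with this catalyst, run here twice on one substrate. No ring of the target is closed in this step; it forms two C–N bonds and two stereocentres. Both stereocentres (later piperazine C2 and C5) are set by the catalyst, whose planar-chiral metallocene and oxazoline substituent select the alkene face; the S catalyst is expected to give S at each centre, as with simple (E)-alkyl-substituted imidates, and the two allyl units on different rings react independently. The step needs enantiofacial selectivity at two alkenes and clean [3,3] rather than ionisation-type [1,3] transfer; the first is secured by catalyst control on the E alkenes fixed in step 4, the second by the primary, non-ionising imidates and the absence of acid. Twofold induction should deplete the wrong enantiomer statistically, so that residual error appears mainly as the separable (R,S) and (S,R) diastereomers.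

Step 7
Reactants: 10 (S,S)-bis(allylic trichloroacetamide)
Product: 12 dibenzyl (S,S)-biscarbamate of the bis(allylic amine), via bis(isocyanate) 11 (not isolated)
Conditions: BnOH (3 equiv), Cs2CO3, DMF, 80 °C
Reagents that add atoms: benzyl alcohol, OCc1ccccc1
Why: Base-induced E1cB loss of trichloromethanide from each N–H trichloroacetamide gives the isocyanate, which one molecule of benzyl alcohol per arm traps as the Cbz carbamate (haloform-type carbamate synthesis); the N-bearing stereocentres are not involved.

Step 8
Reactants: 12 (S,S)-bis(N-Cbz allylic amine)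
Product: 14 (S,S)-bis(N-Cbz-α-amino aldehyde), via bis(ozonide) 13 (not isolated)
Conditions: O3, CH2Cl2, −78 °C (Sudan Red 7B end point); PPh3, −78 °C to rt; aqueous wash, used at once
Reagents that add atoms: ozone, O=[O+][O-]
Why: Ozonolysis with reductive cleavage of the ozonides turns each vinyl group into the formyl carbon that becomes a ring CH2; the alkenes react far faster than the alkoxyarenes, and the N-Cbz α-amino aldehydes should keep their configuration if kept cold and not stored.

Step 9
Reactants: 14 (S,S)-bis(N-Cbz-α-amino aldehyde)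
Product: 17 (S,S)-macrocyclic piperazine phenol (14-membered ring A–O–ring B cyclophane), via bis(α-amino aldehyde) 15 (not isolated), via macrocyclic 2,5-dihydropyrazine 16 (not isolated)
Conditions: H2 (1 atm), Pd/C, MeOH, rt; 14 added slowly to about 1 mM
Reagents that add atoms: none
Why: Hydrogenolysis frees both amines and the phenol, each amine condenses with the aldehyde of the other arm (first the 14-membered ring, then the six-membered ring) and the C=N bonds are hydrogenated on palladium, a cyclodimerisation-type double reductive amination made intramolecular by the diaryl ether; the stereocentres are not the imine carbons, so they are kept provided reduction outruns imine–enamine tautomerism, and only the cis (S,S) arrangement can bridge the two rings.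

Step 10
Reactants: 17 (S,S)-macrocyclic piperazine phenol
Product: 18 N,N'-di-Boc macrocyclic piperazine phenol
Conditions: Boc2O (2.2 equiv), Et3N, CH2Cl2/MeOH, 0 °C to rt
Reagents that add atoms: di-tert-butyl dicarbonate, CC(C)(C)OC(=O)OC(=O)OC(C)(C)C
Why: Carbamate formation at the two secondary amines, which acylate much faster than the phenol in the absence of an acyl-transfer catalyst.

Step 11
Reactants: 18 N,N'-di-Boc macrocyclic piperazine phenol
Product: 19 N,N'-di-Boc ortho-formyl phenol (salicylaldehyde of ring A)
Conditions: MgCl2, Et3N, (CH2O)n, MeCN, reflux; citric acid work-up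
Reagents that add atoms: paraformaldehyde (formaldehyde unit), C=O
Why: Magnesium-mediated ortho-formylation of phenols (Casnati–Skattebøl reaction): the magnesium phenoxide delivers formaldehyde to the only unsubstituted position ortho to the hydroxyl, and a second formaldehyde oxidises the resulting benzylic alkoxide by hydride transfer.

Step 12
Reactants: 19 N,N'-di-Boc ortho-formyl phenol; 20 2,5,6-triaminopyrimidin-4(3H)-one sulfate
Product: 23 N,N'-di-Boc-guanipiperazine A, via Schiff base 21 (not isolated), via 7,8-dihydropurine 22 (not isolated)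
Conditions: NaOAc, DMF/H2O, Ar, 70 °C; then FeCl3·6H2O (2.2 equiv), 70 °C
Reagents that add atoms: none
Why: Traube purine synthesis in its oxidative aldehyde form: the most nucleophilic 5-amino group gives the Schiff base, the 6-amino group adds to the imine carbon, and trivalent iron removes two hydrogens to aromatise the imidazole ring, while the acetate buffer protects the Boc groups.

Step 13
Reactants: 23 N,N'-di-Boc-guanipiperazine A
Product: 24 guanipiperazine A
Conditions: TFA/CH2Cl2 (1:4), 0 °C to rt; then NH3/MeOH
Reagents that add atoms: none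
Why: Acidolysis of the two tert-butyl carbamates (loss of isobutene and CO2); the phenol ring has no free ortho or para position for tert-butylation and no stereocentre is touched.

**Compound list**

1 | 4-(benzyloxy)-3-hydroxybenzaldehyde | O=Cc1ccc(OCc2ccccc2)c(O)c1 | starting material
2 | 4-fluorobenzaldehyde | O=Cc1ccc(F)cc1 | starting material
3 | 4-(benzyloxy)-3-(4-formylphenoxy)benzaldehyde | O=Cc1ccc(Oc2cc(C=O)ccc2OCc2ccccc2)cc1 | intermediate
4 | [4-(benzyloxy)-3-[4-(hydroxymethyl)phenoxy]phenyl]methanol | OCc1ccc(Oc2cc(CO)ccc2OCc2ccccc2)cc1 | intermediate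
5 | 1-(benzyloxy)-4-(bromomethyl)-2-[4-(bromomethyl)phenoxy]benzene | BrCc1ccc(Oc2cc(CBr)ccc2OCc2ccccc2)cc1 | intermediate
6 | (E)-3-(tributylstannyl)prop-2-en-1-ol | CCCC[Sn](CCCC)(CCCC)/C=C/CO | starting material
7 | (2E)-4-[4-(benzyloxy)-3-{4-[(2E)-4-hydroxybut-2-en-1-yl]phenoxy}phenyl]but-2-en-1-ol | OC/C=C/Cc1ccc(Oc2cc(C/C=C/CO)ccc2OCc2ccccc2)cc1 | intermediate
8 | trichloroacetonitrile | N#CC(Cl)(Cl)Cl | starting material
9 | (E,E)-bis(allylic trichloroacetimidate) of 7 | N=C(OC/C=C/Cc1ccc(Oc2cc(C/C=C/COC(=N)C(Cl)(Cl)Cl)ccc2OCc2ccccc2)cc1)C(Cl)(Cl)Cl | intermediate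
10 | (S,S)-bis(allylic trichloroacetamide) | C=C[C@H](Cc1ccc(Oc2cc(C[C@@H](C=C)NC(=O)C(Cl)(Cl)Cl)ccc2OCc2ccccc2)cc1)NC(=O)C(Cl)(Cl)Cl | intermediate
11 | (S,S)-bis(isocyanate) | C=C[C@H](Cc1ccc(Oc2cc(C[C@@H](C=C)N=C=O)ccc2OCc2ccccc2)cc1)N=C=O | intermediate
12 | (S,S)-bis(N-Cbz allylic amine) | C=C[C@H](Cc1ccc(Oc2cc(C[C@@H](C=C)NC(=O)OCc3ccccc3)ccc2OCc2ccccc2)cc1)NC(=O)OCc1ccccc1 | intermediate
13 | bis(1,2,4-trioxolane) of 12 (ozonide carbons as a mixture) | C1(OCOO1)[C@H](Cc1ccc(Oc2cc(C[C@@H](C3OCOO3)NC(=O)OCc3ccccc3)ccc2OCc2ccccc2)cc1)NC(=O)OCc1ccccc1 | intermediate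
14 | (S,S)-bis(N-Cbz-α-amino aldehyde) | O=C[C@H](Cc1ccc(Oc2cc(C[C@@H](C=O)NC(=O)OCc3ccccc3)ccc2OCc2ccccc2)cc1)NC(=O)OCc1ccccc1 | intermediate
15 | (S,S)-bis(α-amino aldehyde), free phenol | O=C[C@H](Cc1ccc(Oc2cc(C[C@@H](C=O)N)ccc2O)cc1)N | intermediate
16 | macrocyclic (S,S)-2,5-dihydropyrazine phenol | c1cc2cc(c1O)Oc1ccc(cc1)C[C@H]1C=N[C@H](C=N1)C2 | intermediate
17 | (S,S)-macrocyclic piperazine phenol | c1cc2cc(c1O)Oc1ccc(cc1)C[C@H]1CN[C@H](CN1)C2 | intermediate
18 | N,N'-di-Boc macrocyclic piperazine phenol | c1cc2cc(c1O)Oc1ccc(cc1)C[C@H]1CN(C(=O)OC(C)(C)C)[C@H](CN1C(=O)OC(C)(C)C)C2 | intermediate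
19 | N,N'-di-Boc ortho-formyl phenol | O=Cc1cc2cc(c1O)Oc1ccc(cc1)C[C@H]1CN(C(=O)OC(C)(C)C)[C@H](CN1C(=O)OC(C)(C)C)C2 | intermediate
20 | 2,5,6-triaminopyrimidin-4(3H)-one sulfate | Nc1nc(N)c(N)c(=O)[nH]1.OS(O)(=O)=O | starting material
21 | Schiff base of 19 with the 5-amino group of the pyrimidinone | Nc1nc(N)c(N=Cc2cc3cc(c2O)Oc2ccc(cc2)C[C@H]2CN(C(=O)OC(C)(C)C)[C@H](CN2C(=O)OC(C)(C)C)C3)c(=O)[nH]1 | intermediate
22 | 8-aryl-7,8-dihydroguanine (C8 unassigned) | Nc1nc2NC(c3cc4cc(c3O)Oc3ccc(cc3)C[C@H]3CN(C(=O)OC(C)(C)C)[C@H](CN3C(=O)OC(C)(C)C)C4)Nc2c(=O)[nH]1 | intermediate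
23 | N,N'-di-Boc-guanipiperazine A | Nc1nc2nc(-c3cc4cc(c3O)Oc3ccc(cc3)C[C@H]3CN(C(=O)OC(C)(C)C)[C@H](CN3C(=O)OC(C)(C)C)C4)[nH]c2c(=O)[nH]1 | intermediate
24 | guanipiperazine A | Nc1nc2nc(-c3cc4cc(c3O)Oc3ccc(cc3)C[C@H]3CN[C@H](CN3)C4)[nH]c2c(=O)[nH]1 | target

**Step count and risks**

Total steps: 13. Longest linear sequence: 13 steps (1 to 24).

Steps most likely to fail:

1. Step 9. Intermolecular condensation to oligomers may compete with closure of the strained 14-membered ring, and the free α-amino aldehyde or the dihydropyrazine may epimerise or tautomerise towards the aromatic pyrazine before it is reduced. The fallback sets out from 14 and comes back at 17, and separates N-deprotection from C–N bond formation. The aldehydes of 14 would be masked with HC(OMe)3, MeOH and catalytic PPTS as the bis(dimethyl acetal) F1. Hydrogenolysis (H2, Pd/C) should then give the configurationally robust, isolable bis(α-amino dimethyl acetal) phenol F2. Aqueous TFA would unmask it to the bis(ammonium aldehyde) bis(trifluoroacetate) F3. This salt would be added slowly to a dilute, acetate-buffered (pH about 5–6) methanol solution of 2-picoline–borane. Each iminium ion should be reduced as it forms (Borch-type reductive amination), so the flat bis-imine need never build up, and 17 results.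

2. Step 6. The second rearrangement may stall through catalyst inhibition, face selectivity may erode at one site to give diastereomer mixtures, or ionisation may compete. The fallback sets out from 7 and comes back at 12, and replaces the sigmatropic nitrogen transfer by an intermolecular allyl-metal substitution. Diol 7 would be converted with ClCO2Me and pyridine into the (E,E)-bis(allylic methyl carbonate) F4. A twofold iridium-catalysed, branch-selective asymmetric allylic amination with benzyl carbamate ([Ir(cod)Cl]2, BINOL-derived bis(1-phenylethyl)amine phosphoramidite, K3PO4, THF) should then give 12 directly. The ligand enantiomer would be chosen on a one-armed model so that nitrogen adds to the same alkene face as in step 6.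

3. Step 12. The electron-rich phenol or the aminopyrimidine may be over-oxidised, chelation of iron by the salicylaldimine may stall ring closure, and the Boc groups may be partly lost. The fallback sets out from 19 and comes back at 23, and uses the non-oxidative Traube closure. Pinnick oxidation (NaClO2, NaH2PO4, 2-methyl-2-butene) would give the salicylic acid F5. Amide coupling to the 5-amino group of 20 (EDC·HCl, HOBt, i-Pr2NEt, DMF) would give the 5-aroylamino-2,6-diaminopyrimidin-4(3H)-one F6. Base-mediated cyclodehydration (aqueous NaOH/EtOH, reflux, under which Boc is stable) should close the imidazole ring to 23.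

**Further compounds**

F1 | step 9 | (S,S)-bis(N-Cbz-α-amino aldehyde dimethyl acetal) | COC(OC)[C@H](Cc1ccc(Oc2cc(C[C@@H](C(OC)OC)NC(=O)OCc3ccccc3)ccc2OCc2ccccc2)cc1)NC(=O)OCc1ccccc1
F2 | step 9 | (S,S)-bis(α-amino aldehyde dimethyl acetal), free phenol | COC(OC)[C@H](Cc1ccc(Oc2cc(C[C@@H](C(OC)OC)N)ccc2O)cc1)N
F3 | step 9 | (S,S)-bis(ammonium aldehyde) bis(trifluoroacetate) | O=C[C@H](Cc1ccc(Oc2cc(C[C@@H](C=O)N)ccc2O)cc1)N.OC(=O)C(F)(F)F.OC(=O)C(F)(F)F
F4 | step 6 | (E,E)-bis(allylic methyl carbonate) of 7 | COC(=O)OC/C=C/Cc1ccc(Oc2cc(C/C=C/COC(=O)OC)ccc2OCc2ccccc2)cc1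
F5 | step 12 | N,N'-di-Boc macrocyclic salicylic acid | OC(=O)c1cc2cc(c1O)Oc1ccc(cc1)C[C@H]1CN(C(=O)OC(C)(C)C)[C@H](CN1C(=O)OC(C)(C)C)C2
F6 | step 12 | 5-aroylamino-2,6-diaminopyrimidin-4(3H)-one | Nc1nc(N)c(NC(=O)c2cc3cc(c2O)Oc2ccc(cc2)C[C@H]2CN(C(=O)OC(C)(C)C)[C@H](CN2C(=O)OC(C)(C)C)C3)c(=O)[nH]1
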